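At early times Saturday's run rose fast and afterwards sank slowly: E read 3.4% at 2.00 min, 6.0% at 8.00 min and 1.2% at 90.0 min.

| flask | D | G | Q | J | remark | time |
|---|---|---|---|---|---|---|
| Saturday's | 1 M | 0.55 M | 1 M | 1 M | run made earlier |  |
| flask | 1.0 M | 1.10 M | 1.00 M | 1.00 M |  | 80 min |

Saturday's run (percent of the D charged)

| time / min | E / % |
|---|---|
| 2.00 | 3.4 |
| 8.00 | 6.0 |
| 25.0 | 4.8 |
| 90.0 | 1.2 |

(readings scatter by 0.5 percentage points)

- what was read earlier has a scatter of 0.5 percentage points, one standard deviation
- no earlier run changes the charge of G; that part of a forecast is a guess

- the moment within 80 min at which there is most E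
- the amount of E, in percent of the D charged, at that time

I kept the books on D, following one molecule to its fork. In Saturday's run, E filled towards its highest reading at about 0.418 /min, while the tail fell at about 0.0213 /min. In that run filling read much faster than draining, so I booked that highest reading, scatter included, as the entry for D going to E. The remaining 94.0% of Saturday's D I booked, as an assumption, to a rival route, which I assumed runs through J. The selectivity factor w, the odds of E over the rival divided by [G]/[J], read off Saturday's run at about 0.116. No earlier run changed G, so holding w constant was my guess. For this flask, [G]/[J] of 1.10 put the E entry at 11.3%.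

The forecast said 10% at 7 min, reading the rise as “relaxation towards a reversible exchange”. My entry stood above its figure and came from the fork instead.

This flask peaked at 8.49 min with 9.70% of E, below my entry.

    D + G ⇌ Q + E (K = 0.910, k = 0.0420 /M/min)
    E + G ⇌ Q + Z (K = 1.50, k = 0.0200 /M/min)
    J + D → L (k = 0.400 /M/min)

At that peak this flask's books read D 16.4%, E 9.70%, Z 1.20% and L 72.7%, each in percent of the D charged. In the neighbouring flask, with 1.9 M of G and J as before, the same w and a [G]/[J] of 1.90 gave an entry of 18.1%. That flask's highest E was lower, at 14.2%.

(Readings and results are calculated for an exercise; noise was put on by code.)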